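**Retrosynthetic overview** (eudesmane numbering: ring A = C1–C5 and C10, ring B = C5–C10, C14 on C10, C15 on C4)
1. The target is eudesm-3-en-6-yl (E)-p-coumarate, (5R,6R,7S,10R); the O6–acyl bond is cut last, giving eudesm-3-en-6-ol and a phenol-protected p-coumaric acid.
2. Ring A is opened at C3=C4 (McMurry coupling of a C3 aldehyde with the C4 methyl ketone) and the side chain at C1–C2 (Wittig), leaving a ring B keto-ester.
3. The strategy rests on ring B: C10 (quaternary, C14), C5 and C6 are contiguous stereocentres, with acyl-type carbons C1 on C10 and C4 on C5 trans to each other and oxygen on C6. This is the retron of a 1-silyloxy-2-isopropylbutadiene (C6–C9) adding across C5=C10 of an (E)-3-acetylmethacrylate.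
4. Ring order: ring B first (Diels–Alder, forms C5–C6 and C9–C10, sets C5, C6, C10); C7 by hydrogenation anti to the C6 silyl ether; ring A second.
5. Diene from 3-methylbutanal and acetaldehyde (directed aldol, dienol silylation); dienophile from methylglyoxal by Wittig olefination.

Key step: step 5

Remark: β denotes the face of ring B that carries the C14 methyl; the target SMILES is read as 5α-H, 6β-O, 7β-isopropyl, 10β-methyl. The carbinol centre formed at C4 in step 6 is a mixture of epimers and is erased in step 7.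

**Route**

Step 1
Reactants: 1 3-methylbutanal
Product: 2 (E)-N-cyclohexyl-3-methylbutan-1-imine
Conditions: cyclohexylamine, 4 Å molecular sieves, Et2O, 0 °C → rt; distil
Reagents that add atoms: cyclohexylamine, NC1CCCCC1
Why: Imine condensation of an unhindered aldehyde with a primary amine goes to completion once water is removed, and the imine prevents self-aldol reaction of 1 in the next step.

Step 2
Reactants: 2 (E)-N-cyclohexyl-3-methylbutan-1-imine; 3 acetaldehyde
Product: 6 (E)-2-(propan-2-yl)but-2-enal, via lithium aza-enolate 4 (not isolated), via hydroxy imine 5 (not isolated)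
Conditions: LiN(i-Pr)2, THF, −78 °C; 3, −78 °C; then aq. (CO2H)2, reflux
Reagents that add atoms: water, O
Why: Directed aldol condensation through the metalated aldimine (Wittig directed aldol) makes 1 the only donor and acetaldehyde the only acceptor, and acid hydrolysis frees the aldehyde and dehydrates the aldol to the conjugated enal, whose alkene geometry is lost in step 3 and therefore does not matter.

Step 3
Reactants: 6 (E)-2-(propan-2-yl)but-2-enal
Product: 7 (1E)-1-(tert-butyldimethylsilyloxy)-2-(propan-2-yl)buta-1,3-diene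
Conditions: t-BuMe2SiOTf, Et3N, Et2O, 0 °C → rt
Reagents that add atoms: tert-butyldimethylsilyl trifluoromethanesulfonate, CC(C)(C)[Si](C)(C)OS(=O)(=O)C(F)(F)F
Why: Vinylogous enol silylation: O-silylation of the s-trans enal gives a silyloxyallyl cation that loses a proton from the γ-methyl group, which should place the silyloxy group trans to the new vinyl group (1E); any (1Z) isomer cannot reach the s-cis conformation and stays inert in step 5.

Step 4
Reactants: 8 methylglyoxal (40% aqueous solution); 9 methyl 2-(triphenylphosphoranylidene)propanoate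
Product: 10 methyl (E)-2-methyl-4-oxopent-2-enoate
Conditions: CH2Cl2, 0 °C → rt
Reagents that add atoms: none
Why: Wittig olefination with a stabilised ylide attacks only the aldehyde carbon of methylglyoxal and should give the (E)-alkene with acetyl trans to the ester.

Step 5
Reactants: 7 (1E)-1-(tert-butyldimethylsilyloxy)-2-(propan-2-yl)buta-1,3-diene; 10 methyl (E)-2-methyl-4-oxopent-2-enoate
Product: 11 methyl (1R,5S,6S)-6-acetyl-5-(tert-butyldimethylsilyloxy)-1-methyl-4-(propan-2-yl)cyclohex-3-ene-1-carboxylate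
Conditions: 3,3-diphenyl-1-(2-methylphenyl)tetrahydro-1H,3H-pyrrolo[1,2-c][1,3,2]oxazaborole (20 mol%, as the enantiomer that leads to the 1R,5S,6S series), Tf2NH (18 mol%), CH2Cl2, −78 → −40 °C
Reagents that add atoms: none
Why: The N-protonated oxazaborolidine binds the ketone oxygen of 10 (more basic than the ester) and puts the largest LUMO coefficient on C10, while the silyloxy donor makes the unsubstituted terminus C9 of 7 the nucleophilic end, so a concerted, asynchronous [4+2] cycloaddition should form C9–C10 ahead of C5–C6 and give only the regioisomer with oxygen next to the acetyl-bearing carbon. The closest known reaction type is the oxazaborolidinium-catalysed Diels–Alder reaction of acyclic enones and fumarate-type dienophiles with silyloxydienes. Ring B closes as a six-membered carbocycle in the cycloaddition itself, the bond C5–C6 completing the ring. Suprafacial addition to the (E)-alkene fixes C5 relative to C10 (acetyl cis to C14, trans to the ester), the endo position of the boron-bound acetyl under the (1E)-diene fixes C6 (silyloxy cis to acetyl), and the catalyst fixes the absolute sense: the s-trans enone is held by the B–O bond and an α-C–H···O contact, one face is covered by an aryl group, and the diene has to add to the 2Re,3Re face of 10. A one-point-binding cationic boron acid is chosen because the trans-disposed carbonyls of 10 cannot chelate one metal centre, as a bis(oxazoline) complex of divalent copper would require; the sense of induction follows the hand of the catalyst and both enantiomers are equally available. The step needs regio-, endo and facial selectivity and enough reactivity to form the quaternary C10; these rest on ketone-selective activation, the electron-rich diene and the second acceptor on C10.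

Step 6
Reactants: 11 methyl (1R,5S,6S)-6-acetyl-5-(tert-butyldimethylsilyloxy)-1-methyl-4-(propan-2-yl)cyclohex-3-ene-1-carboxylate
Product: 12 1-[2-(tert-butyldimethylsilyloxy)-6-(hydroxymethyl)-6-methyl-3-(propan-2-yl)cyclohex-3-en-1-yl]ethan-1-ol (ring stereocentres as in 11; carbinol carbon as a mixture of epimers)
Conditions: LiAlH4, THF, 0 °C → rt; aq. potassium sodium tartrate
Reagents that add atoms: none
Why: Hydride reduction with LiAlH4 converts the ketone and the hindered ester to alcohols while the silyl ether and the ring alkene are inert, and the new carbinol centre is removed again in step 7.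

Step 7
Reactants: 12 1-[2-(tert-butyldimethylsilyloxy)-6-(hydroxymethyl)-6-methyl-3-(propan-2-yl)cyclohex-3-en-1-yl]ethan-1-ol
Product: 13 (1R,5S,6S)-6-acetyl-5-(tert-butyldimethylsilyloxy)-1-methyl-4-(propan-2-yl)cyclohex-3-ene-1-carbaldehyde
Conditions: (COCl)2, DMSO, CH2Cl2, −78 °C; Et3N, −78 → 0 °C
Reagents that add atoms: none
Why: Swern oxidation activates both hydroxyls as alkoxysulfonium ions before base is added, so no hydroxy-aldehyde can close to a lactol and over-oxidise to a lactone, the aldehyde has no α-hydrogen and the C5 centre next to the ketone should survive the cold amine base.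

Step 8
Reactants: 13 (1R,5S,6S)-6-acetyl-5-(tert-butyldimethylsilyloxy)-1-methyl-4-(propan-2-yl)cyclohex-3-ene-1-carbaldehyde; 14 (triphenylphosphoranylidene)acetaldehyde
Product: 15 (2E)-3-[6-acetyl-5-(tert-butyldimethylsilyloxy)-1-methyl-4-(propan-2-yl)cyclohex-3-en-1-yl]prop-2-enal (ring stereocentres as in 13)
Conditions: toluene, 90 °C
Reagents that add atoms: none
Why: Wittig reaction of the stabilised formyl ylide adds C2 and C3 at the aldehyde only, the methyl ketone being unreactive towards this ylide, and should give the (E)-enal.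

Step 9
Reactants: 15 (2E)-3-[6-acetyl-5-(tert-butyldimethylsilyloxy)-1-methyl-4-(propan-2-yl)cyclohex-3-en-1-yl]prop-2-enal
Product: 16 3-[2-acetyl-3-(tert-butyldimethylsilyloxy)-1-methyl-4-(propan-2-yl)cyclohexyl]propanal (C5, C6, C10 as in 13; isopropyl cis to the silyloxy group)
Conditions: H2 (4 bar), Pd/C (10 wt% Pd), EtOAc, rt
Reagents that add atoms: none
Why: Heterogeneous catalytic hydrogenation reduces the conjugated C1=C2 bond and then C7=C8 from the face opposite the allylic silyloxy group (held pseudoaxial by allylic strain with the isopropyl group), the acetyl group and the C14 methyl, which should place H7 on the α face and the isopropyl group cis to O6, while both carbonyl groups survive in a non-alcoholic solvent.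

Step 10
Reactants: 16 3-[2-acetyl-3-(tert-butyldimethylsilyloxy)-1-methyl-4-(propan-2-yl)cyclohexyl]propanal
Product: 17 tert-butyl{[(1R,2S,4aR,8aR)-4a,8-dimethyl-2-(propan-2-yl)-1,2,3,4,4a,5,6,8a-octahydronaphthalen-1-yl]oxy}dimethylsilane
Conditions: TiCl3(DME)1.5, Zn–Cu couple, DME, reflux; 16 added slowly by syringe pump
Reagents that add atoms: none
Why: Intramolecular McMurry coupling joins the C3 aldehyde and the C4 ketone through a titanium pinacolate that is deoxygenated to the alkene, which closes six-membered ring A with the double bond fixed at C3=C4 and the trans ring fusion already set by C5 and C10, silyl ethers being tolerated by low-valent titanium.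

Step 11
Reactants: 17 tert-butyl{[(1R,2S,4aR,8aR)-4a,8-dimethyl-2-(propan-2-yl)-1,2,3,4,4a,5,6,8a-octahydronaphthalen-1-yl]oxy}dimethylsilane
Product: 18 (1R,2S,4aR,8aR)-4a,8-dimethyl-2-(propan-2-yl)-1,2,3,4,4a,5,6,8a-octahydronaphthalen-1-ol
Conditions: Bu4NF, THF, 50 °C
Reagents that add atoms: none
Why: Fluoride-induced desilylation cleaves the Si–O bond without touching the C6–O bond or the trisubstituted alkene, mild heating compensating for the hindered axial position.

Step 12
Reactants: 19 (E)-p-coumaric acid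
Product: 21 (2E)-3-[4-(tert-butyldimethylsilyloxy)phenyl]prop-2-enoic acid, via bis-silyl derivative 20 (not isolated)
Conditions: t-BuMe2SiCl, imidazole, DMF, rt; then AcOH, THF–H2O, rt
Reagents that add atoms: tert-butyldimethylsilyl chloride, CC(C)(C)[Si](C)(C)Cl
Why: Silylation of both acidic hydroxyls followed by selective hydrolysis of the far more labile silyl ester leaves the aryl silyl ether, which keeps the phenol from competing in the acylation.

Step 13
Reactants: 18 (1R,2S,4aR,8aR)-4a,8-dimethyl-2-(propan-2-yl)-1,2,3,4,4a,5,6,8a-octahydronaphthalen-1-ol; 21 (2E)-3-[4-(tert-butyldimethylsilyloxy)phenyl]prop-2-enoic acid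
Product: 23 (1R,2S,4aR,8aR)-4a,8-dimethyl-2-(propan-2-yl)-1,2,3,4,4a,5,6,8a-octahydronaphthalen-1-yl (2E)-3-[4-(tert-butyldimethylsilyloxy)phenyl]prop-2-enoate, via acyl chloride 22 (not isolated)
Conditions: 21, (COCl)2, cat. DMF, CH2Cl2, 0 °C → rt, evaporate; then 18, 4-(dimethylamino)pyridine, Et3N, toluene, 80 °C
Reagents that add atoms: none
Why: Acylation of the hindered axial alcohol by the acyl chloride under nucleophilic catalysis (acylpyridinium intermediate) forms the ester at oxygen, so the C6 configuration and the (E)-alkene are retained.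

Step 14
Reactants: 23 (1R,2S,4aR,8aR)-4a,8-dimethyl-2-(propan-2-yl)-1,2,3,4,4a,5,6,8a-octahydronaphthalen-1-yl (2E)-3-[4-(tert-butyldimethylsilyloxy)phenyl]prop-2-enoate
Product: 24 (1R,2S,4aR,8aR)-4a,8-dimethyl-2-(propan-2-yl)-1,2,3,4,4a,5,6,8a-octahydronaphthalen-1-yl (2E)-3-(4-hydroxyphenyl)prop-2-enoate (CNP0220414.1)
Conditions: Bu4NF, AcOH, THF, 0 °C
Reagents that add atoms: none
Why: Fluoride cleavage of an aryl silyl ether is fast at 0 °C, and buffering with acetic acid keeps the hindered cinnamate ester and the alkene geometry intact.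

**Compound list**
1 | 3-methylbutanal | CC(C)CC=O | starting material
2 | (E)-N-cyclohexyl-3-methylbutan-1-imine | CC(C)C/C=N/C1CCCCC1 | intermediate
3 | acetaldehyde | CC=O | starting material
4 | lithium cyclohexyl(3-methylbut-1-en-1-yl)amide (lithium aza-enolate of 2) | CC(C)C=CN([Li])C1CCCCC1 | intermediate
5 | 3-[(cyclohexylimino)methyl]-4-methylpentan-2-ol (mixture of diastereomers) | CC(O)C(C=NC1CCCCC1)C(C)C | intermediate
6 | (E)-2-(propan-2-yl)but-2-enal | C/C=C(/C=O)C(C)C | intermediate
7 | (1E)-1-(tert-butyldimethylsilyloxy)-2-(propan-2-yl)buta-1,3-diene | C=C/C(C(C)C)=C/O[Si](C)(C)C(C)(C)C | intermediate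
8 | methylglyoxal | CC(=O)C=O | starting material
9 | methyl 2-(triphenylphosphoranylidene)propanoate | COC(=O)C(C)=P(c1ccccc1)(c1ccccc1)c1ccccc1 | starting material
10 | methyl (E)-2-methyl-4-oxopent-2-enoate | CC(=O)/C=C(\C)C(=O)OC | intermediate
11 | methyl (1R,5S,6S)-6-acetyl-5-(tert-butyldimethylsilyloxy)-1-methyl-4-(propan-2-yl)cyclohex-3-ene-1-carboxylate | CC(=O)[C@@H]1[C@H](O[Si](C)(C)C(C)(C)C)C(C(C)C)=CC[C@@]1(C)C(=O)OC | intermediate
12 | 1-[2-(tert-butyldimethylsilyloxy)-6-(hydroxymethyl)-6-methyl-3-(propan-2-yl)cyclohex-3-en-1-yl]ethan-1-ol (carbinol epimers) | CC(O)[C@@H]1[C@H](O[Si](C)(C)C(C)(C)C)C(C(C)C)=CC[C@@]1(C)CO | intermediate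
13 | (1R,5S,6S)-6-acetyl-5-(tert-butyldimethylsilyloxy)-1-methyl-4-(propan-2-yl)cyclohex-3-ene-1-carbaldehyde | CC(=O)[C@@H]1[C@H](O[Si](C)(C)C(C)(C)C)C(C(C)C)=CC[C@@]1(C)C=O | intermediate
14 | (triphenylphosphoranylidene)acetaldehyde | O=CC=P(c1ccccc1)(c1ccccc1)c1ccccc1 | starting material
15 | (2E)-3-[6-acetyl-5-(tert-butyldimethylsilyloxy)-1-methyl-4-(propan-2-yl)cyclohex-3-en-1-yl]prop-2-enal | CC(=O)[C@@H]1[C@H](O[Si](C)(C)C(C)(C)C)C(C(C)C)=CC[C@@]1(C)/C=C/C=O | intermediate
16 | 3-[2-acetyl-3-(tert-butyldimethylsilyloxy)-1-methyl-4-(propan-2-yl)cyclohexyl]propanal | CC(=O)[C@@H]1[C@H](O[Si](C)(C)C(C)(C)C)[C@H](C(C)C)CC[C@@]1(C)CCC=O | intermediate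
17 | tert-butyl{[(1R,2S,4aR,8aR)-4a,8-dimethyl-2-(propan-2-yl)-1,2,3,4,4a,5,6,8a-octahydronaphthalen-1-yl]oxy}dimethylsilane | CC1=CCC[C@]2(C)CC[C@@H](C(C)C)[C@@H](O[Si](C)(C)C(C)(C)C)[C@@H]12 | intermediate
18 | (1R,2S,4aR,8aR)-4a,8-dimethyl-2-(propan-2-yl)-1,2,3,4,4a,5,6,8a-octahydronaphthalen-1-ol | CC1=CCC[C@]2(C)CC[C@@H](C(C)C)[C@@H](O)[C@@H]12 | intermediate
19 | (E)-p-coumaric acid | OC(=O)/C=C/c1ccc(O)cc1 | starting material
20 | tert-butyldimethylsilyl (2E)-3-[4-(tert-butyldimethylsilyloxy)phenyl]prop-2-enoate | CC(C)(C)[Si](C)(C)OC(=O)/C=C/c1ccc(O[Si](C)(C)C(C)(C)C)cc1 | intermediate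
21 | (2E)-3-[4-(tert-butyldimethylsilyloxy)phenyl]prop-2-enoic acid | OC(=O)/C=C/c1ccc(O[Si](C)(C)C(C)(C)C)cc1 | intermediate
22 | (2E)-3-[4-(tert-butyldimethylsilyloxy)phenyl]prop-2-enoyl chloride | ClC(=O)/C=C/c1ccc(O[Si](C)(C)C(C)(C)C)cc1 | intermediate
23 | (1R,2S,4aR,8aR)-4a,8-dimethyl-2-(propan-2-yl)-1,2,3,4,4a,5,6,8a-octahydronaphthalen-1-yl (2E)-3-[4-(tert-butyldimethylsilyloxy)phenyl]prop-2-enoate | CC1=CCC[C@]2(C)CC[C@@H](C(C)C)[C@@H](OC(=O)/C=C/c3ccc(O[Si](C)(C)C(C)(C)C)cc3)[C@@H]12 | intermediate
24 | (1R,2S,4aR,8aR)-4a,8-dimethyl-2-(propan-2-yl)-1,2,3,4,4a,5,6,8a-octahydronaphthalen-1-yl (2E)-3-(4-hydroxyphenyl)prop-2-enoate | CC1=CCC[C@]2(C)CC[C@@H](C(C)C)[C@@H](OC(=O)/C=C/c3ccc(O)cc3)[C@@H]12 | target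

**Step count**
Total: 14 steps. Longest linear sequence: 12 steps (steps 1, 2, 3, 5, 6, 7, 8, 9, 10, 11, 13, 14).

**Steps most likely to fail**

1. Step 5. The dienophile is held by a single Lewis-acid contact, so facial discrimination may be poor; the silyl enol ether may also add in a Mukaiyama–Michael sense without ring closure, or transfer its silyl group and start an achiral background reaction.
Fallback (two-point binding; sets out from 9 and 7, returns at 11): Wittig reaction of 9 with glyoxylic acid monohydrate should give (2E)-4-methoxy-3-methyl-4-oxobut-2-enoic acid F1. Its pivaloyl mixed anhydride (t-BuCOCl, Et3N, THF) acylates 1,3-oxazolidin-2-one in the presence of LiCl to give 3-[(2E)-4-methoxy-3-methyl-4-oxobut-2-enoyl]-1,3-oxazolidin-2-one F2, in which the chelating imide carbonyl takes the place of the ketone. Cycloaddition of F2 with 7 under the divalent copper complex [Cu((S,S)-t-Bu-box)](SbF6)2 (box = 2,2'-(propane-2,2-diyl)bis[(4S)-4-tert-butyl-4,5-dihydro-1,3-oxazole]) in CH2Cl2 at low temperature should keep the regio- and endo sense and expose the Re face of the imide α-carbon, giving methyl (1R,5S,6S)-5-(tert-butyldimethylsilyloxy)-1-methyl-6-[(2-oxo-1,3-oxazolidin-3-yl)carbonyl]-4-(propan-2-yl)cyclohex-3-ene-1-carboxylate F3. Aminolysis with MeNH(OMe)·HCl and Me3Al gives methyl (1R,5S,6S)-5-(tert-butyldimethylsilyloxy)-6-[methoxy(methyl)carbamoyl]-1-methyl-4-(propan-2-yl)cyclohex-3-ene-1-carboxylate F4, and MeMgBr (THF, −20 °C), which should spare the hindered ester on the quaternary carbon, gives 11.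

2. Step 9. In the conformationally mobile monocyclic ring, hydrogen may be delivered to the wrong face of C7=C8, or the double bond may migrate on palladium towards the tetrasubstituted positions before it is reduced.
Fallback (C7 is set on the rigid decalin; sets out from 15, returns at 17): uptake of one equivalent of H2 over Pd/C in EtOAc reduces only the conjugated disubstituted alkene to give 3-[6-acetyl-5-(tert-butyldimethylsilyloxy)-1-methyl-4-(propan-2-yl)cyclohex-3-en-1-yl]propanal F5. Pinacol cyclisation with samarium diiodide (SmI2, THF, t-BuOH, −78 °C) closes ring A as the cis-3,4-diol 1-(tert-butyldimethylsilyloxy)-4a,8-dimethyl-2-(propan-2-yl)-1,4,4a,5,6,7,8,8a-octahydronaphthalene-7,8-diol F6. In this trans-decalin the axial C14 methyl and the axial silyloxy group block the β face, so hydrogenation (H2, Pd/C, EtOAc) should give 1-(tert-butyldimethylsilyloxy)-4a,8-dimethyl-2-(propan-2-yl)decahydronaphthalene-7,8-diol F7 with the 7β-isopropyl group. Corey–Winter olefination then follows: 1,1'-thiocarbonyldiimidazole in hot toluene gives the cyclic thionocarbonate F8 of the 7,8-diol, and P(OMe)3 at 110 °C gives 17.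

3. Step 10. Low-valent titanium may stop at the pinacol stage, couple two molecules, or reductively expel the β-silyloxy group.
Fallback (ring closure by metathesis; sets out from 16, returns at 17): Wittig methylenation of both carbonyl groups (Ph3P=CH2, THF, 0 °C → rt) gives tert-butyl{[6-(but-3-en-1-yl)-6-methyl-3-(propan-2-yl)-2-(prop-1-en-2-yl)cyclohexyl]oxy}dimethylsilane F9. Ring-closing metathesis with the second-generation Grubbs catalyst (H2IMes)(PCy3)Cl2Ru=CHPh in CH2Cl2 at 40 °C then forms the trisubstituted C3=C4 bond and gives 17.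

**Further compounds**
F1 | step 5 | (2E)-4-methoxy-3-methyl-4-oxobut-2-enoic acid | COC(=O)/C(C)=C/C(=O)O
F2 | step 5 | 3-[(2E)-4-methoxy-3-methyl-4-oxobut-2-enoyl]-1,3-oxazolidin-2-one | COC(=O)/C(C)=C/C(=O)N1CCOC1=O
F3 | step 5 | methyl (1R,5S,6S)-5-(tert-butyldimethylsilyloxy)-1-methyl-6-[(2-oxo-1,3-oxazolidin-3-yl)carbonyl]-4-(propan-2-yl)cyclohex-3-ene-1-carboxylate | O=C2OCCN2C(=O)[C@@H]1[C@H](O[Si](C)(C)C(C)(C)C)C(C(C)C)=CC[C@@]1(C)C(=O)OC
F4 | step 5 | methyl (1R,5S,6S)-5-(tert-butyldimethylsilyloxy)-6-[methoxy(methyl)carbamoyl]-1-methyl-4-(propan-2-yl)cyclohex-3-ene-1-carboxylate | CON(C)C(=O)[C@@H]1[C@H](O[Si](C)(C)C(C)(C)C)C(C(C)C)=CC[C@@]1(C)C(=O)OC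
F5 | step 9 | 3-[6-acetyl-5-(tert-butyldimethylsilyloxy)-1-methyl-4-(propan-2-yl)cyclohex-3-en-1-yl]propanal | CC(=O)[C@@H]1[C@H](O[Si](C)(C)C(C)(C)C)C(C(C)C)=CC[C@@]1(C)CCC=O
F6 | step 9 | 1-(tert-butyldimethylsilyloxy)-4a,8-dimethyl-2-(propan-2-yl)-1,4,4a,5,6,7,8,8a-octahydronaphthalene-7,8-diol (cis-diol) | CC1(O)C(O)CC[C@]2(C)CC=C(C(C)C)[C@@H](O[Si](C)(C)C(C)(C)C)[C@@H]12
F7 | step 9 | 1-(tert-butyldimethylsilyloxy)-4a,8-dimethyl-2-(propan-2-yl)decahydronaphthalene-7,8-diol (cis-diol) | CC1(O)C(O)CC[C@]2(C)CC[C@@H](C(C)C)[C@@H](O[Si](C)(C)C(C)(C)C)[C@@H]12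
F8 | step 9 | cyclic thionocarbonate of the 7,8-diol F7 | CC12OC(=S)OC1CC[C@]1(C)CC[C@@H](C(C)C)[C@@H](O[Si](C)(C)C(C)(C)C)[C@@H]21
F9 | step 10 | tert-butyl{[6-(but-3-en-1-yl)-6-methyl-3-(propan-2-yl)-2-(prop-1-en-2-yl)cyclohexyl]oxy}dimethylsilane | C=C(C)[C@@H]1[C@H](O[Si](C)(C)C(C)(C)C)[C@H](C(C)C)CC[C@@]1(C)CCC=C
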